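**Retrosynthetic overview**
1. Key disconnection: the C1=O bond of the aryl ketone. The oxygen comes from water added across the (2,6-dimethoxyphenyl)alkyne of a diaryl nona-1,8-diyne, at the benzylic carbon only and at this alkyne only.
2. The C8–C9 alkyne next to the phenol ring is a masked CH2CH2 unit. It is saturated in the same flask once the C–O bond is in place.
3. The diaryl diyne comes from nona-1,8-diyne, which supplies all nine chain carbons, by two Sonogashira couplings: first the hindered 2-iodo-1,3-dimethoxybenzene, then 4-iodophenol.
4. No ring is formed. Both benzene rings are bought with their oxygen substituents in place, and no protecting group is used.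

Assumption: the target has no stereocentre and no stereogenic double bond, so it is one achiral compound and no step has to control configuration.

**Route**

Step 1
Reactants: 1 2-iodo-1,3-dimethoxybenzene; 2 nona-1,8-diyne (4 equiv)
Product: 3 1,3-dimethoxy-2-(nona-1,8-diyn-1-yl)benzene
Conditions: PdCl2(PPh3)2 (3 mol %), CuI (5 mol %), Et3N (3 equiv), DMF, 60 °C, 12 h, under argon; excess 2 distilled off and reused
Reagents that add atoms: none
Why: Sonogashira coupling, in which the aryl iodide adds oxidatively to zerovalent palladium even when flanked by two methoxy groups, the slim copper acetylide meets little steric hindrance, and the fourfold excess of the symmetrical diyne keeps double coupling near 10 %.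

Step 2
Reactants: 3 1,3-dimethoxy-2-(nona-1,8-diyn-1-yl)benzene (1.05 equiv); 4 4-iodophenol
Product: 5 4-[9-(2,6-dimethoxyphenyl)nona-1,8-diyn-1-yl]phenol
Conditions: PdCl2(PPh3)2 (2 mol %), CuI (4 mol %), Et3N (3 equiv), THF, 25–40 °C, under argon
Reagents that add atoms: none
Why: Sonogashira coupling, in which 4-iodophenol is an unhindered, reactive iodide that couples near room temperature without protection of the OH group, while the internal aryl alkyne of 3 has no acetylenic C–H bond and stays untouched.

Step 3
Reactants: 5 4-[9-(2,6-dimethoxyphenyl)nona-1,8-diyn-1-yl]phenol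
Product: 7 1-(2,6-dimethoxyphenyl)-9-(4-hydroxyphenyl)nonan-1-one, via alkynyl ketone 6 (not isolated)
Conditions: TfOH (5 mol %), H2O (5 equiv), CF3CH2OH, 0 to 25 °C, HPLC control, stopped at about 97 % conversion of 5; then NaHCO3 (10 mol %), 10% Pd/C, H2 (1 atm), 25 °C
Reagents that add atoms: water, O
Why: Proposed new method: site-selective Brønsted acid hydration of one of two donor-aryl alkynes in the same molecule, in which rate-limiting protonation at C2 gives the linear alpha-aryl vinyl cation at C1 stabilised by two ortho methoxy groups (sum of sigma-plus about -1.3) whereas a cation at C9 has only one para hydroxy group (sigma-plus -0.92), so that with rho-plus near -4 the dimethoxyphenyl alkyne should react some 50 to 100 times faster, water is captured at C1 only because a cation at C2 has no aryl conjugation and the ortho methoxy oxygen cannot close a ring onto C1 (hence no benzofuran, the usual risk under pi-acidic metal catalysis), and tautomerisation gives ketone 6; the closest known reaction type is the TfOH- or p-TsOH-catalysed Markovnikov hydration of a single electron-rich aryl alkyne, which has not been used to tell two activated aryl alkynes apart in a diyne carrying a free phenol, and the Pd/C hydrogenation that follows neutralisation is standard and spares the twisted, doubly ortho-substituted aryl ketone.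

**Compound list**
1 | 2-iodo-1,3-dimethoxybenzene | COc1cccc(OC)c1I | starting material
2 | nona-1,8-diyne | C#CCCCCCC#C | starting material
3 | 1,3-dimethoxy-2-(nona-1,8-diyn-1-yl)benzene | COc1cccc(OC)c1C#CCCCCCC#C | intermediate
4 | 4-iodophenol | Oc1ccc(I)cc1 | starting material
5 | 4-[9-(2,6-dimethoxyphenyl)nona-1,8-diyn-1-yl]phenol | COc1cccc(OC)c1C#CCCCCCC#Cc1ccc(O)cc1 | intermediate
6 | 1-(2,6-dimethoxyphenyl)-9-(4-hydroxyphenyl)non-8-yn-1-one | COc1cccc(OC)c1C(=O)CCCCCCC#Cc1ccc(O)cc1 | intermediate
7 | 1-(2,6-dimethoxyphenyl)-9-(4-hydroxyphenyl)nonan-1-one | COc1cccc(OC)c1C(=O)CCCCCCCCc1ccc(O)cc1 | target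

**Total step count:** 3. **Longest linear sequence:** 3 (1 → 3 → 5 → 7).

**Steps most likely to fail**

- **Step 3 (the new step).**
  - Risk: the rate gap between the two alkynes may be smaller than estimated. Some hydration would then occur at C9 and give a diketone, or unreacted 5 would be carried into the hydrogenation.
  - Fallback: it sets out from 3 and comes back at 6. The order of events is changed so that no second donor-aryl alkyne is present when water is added.
  - The known p-TsOH·H2O-catalysed hydration (EtOH/H2O, 70 °C) attacks alkoxyaryl alkynes and leaves aliphatic terminal alkynes alone. It converts 3 into 1-(2,6-dimethoxyphenyl)non-8-yn-1-one F1.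
  - Sonogashira coupling of F1 with 4 (PdCl2(PPh3)2, CuI, Et3N, THF, 25 °C) gives 6, now isolated. It is hydrogenated over 10% Pd/C as in the second half of step 3 to give 7. This costs one extra step.

- **Step 1.**
  - Risk: oxidative addition and transmetalation at the electron-rich, doubly ortho-substituted iodide may be slow. Oxidative dimerisation of the diyne and double coupling would then take over.
  - Fallback: it sets out from 1 and 2 and comes back at 3. The polarity of the coupling is reversed, so the hindered arene enters as the nucleophile.
  - Compound 2 (4 equiv) with NBS (1 equiv) and AgNO3 (10 mol %) in acetone gives 1-bromonona-1,8-diyne F2.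
  - Compound 1 with zinc dust and LiCl in THF at 50–70 °C gives (2,6-dimethoxyphenyl)zinc iodide F3.
  - Negishi coupling of F3 with F2 (Pd(PPh3)4, 3 mol %, THF, 25 °C) gives 3. No copper or amine is present, so the free terminal alkyne does not react.

- **Step 2.**
  - Risk: copper-mediated homocoupling of the valuable alkyne 3, and binding of phenoxide to copper, may lower the yield and leave metal traces that disturb step 3.
  - Fallback: it sets out from 4 and comes back at 5. It is a masked-phenol detour.
  - Compound 4 with Ac2O in pyridine gives 4-iodophenyl acetate F4, a more electrophilic iodide with no acidic OH.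
  - Sonogashira coupling of F4 with 3 under the conditions of step 2 gives 4-[9-(2,6-dimethoxyphenyl)nona-1,8-diyn-1-yl]phenyl acetate F5.
  - Methanolysis of F5 (K2CO3, 20 mol %, MeOH, 25 °C) gives 5.

Further compounds
F1 | step 3 | 1-(2,6-dimethoxyphenyl)non-8-yn-1-one | COc1cccc(OC)c1C(=O)CCCCCCC#C
F2 | step 1 | 1-bromonona-1,8-diyne | BrC#CCCCCCC#C
F3 | step 1 | (2,6-dimethoxyphenyl)zinc iodide | COc1cccc(OC)c1[Zn]I
F4 | step 2 | 4-iodophenyl acetate | CC(=O)Oc1ccc(I)cc1
F5 | step 2 | 4-[9-(2,6-dimethoxyphenyl)nona-1,8-diyn-1-yl]phenyl acetate | COc1cccc(OC)c1C#CCCCCCC#Cc1ccc(OC(C)=O)cc1
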